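**Retrosynthetic overview**

1. Erythbigenin ← MOM removal ← bis-MOM isoflavone ← ring C closed last by inserting C2 between O1 and C3 of a 2,4,6-trihydroxyphenyl benzyl ketone (DMF-DMA).
2. The route rests on ring A (C4a, C5, C6, C7, C8, C8a): a phloroglucinol with oxygen on C5, C7 and C8a and the C4 carbonyl on C4a, the fold of a linear tetraketide. It is cut at C4a–C5 to methyl 8-aryl-3,5,7-trioxooctanoate (Claisen closure of chain C6 onto ester carbon C1).
3. Triketo ester ← trianion of methyl 3,5-dioxohexanoate (from dehydroacetic acid) + ring B arylacetic Weinreb amide (chain C6–C7 bond).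
4. Ring B ← homovanillic acid: C5 hydroxylation (bromination, copper-mediated hydrolysis), MOM protection, 2,6-dibromination, double linear-selective Negishi prenylation.
5. Ring order: ring B is bought as an arene, ring A is built in step 10, ring C in step 11.

Key step: step 10

Assumption: the target is the achiral isoflavone as drawn (no stereocentres, no E/Z element in the prenyl groups). Homovanillic acid, dehydroacetic acid, prenyl bromide and Mg(OMe)2 in MeOH are taken as commercial, and prenylzinc bromide is made beforehand from prenyl bromide, Zn dust and LiCl in THF.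

**Route**

Step 1
Reactants: 1 homovanillic acid (2-(4-hydroxy-3-methoxyphenyl)acetic acid)
Product: 2 2-(3-bromo-4-hydroxy-5-methoxyphenyl)acetic acid
Conditions: Br2 (1.05 equiv), AcOH, 15 °C → rt
Reagents that add atoms: bromine, BrBr
Why: Electrophilic aromatic bromination: the free phenol is the strongest director, its para position carries the side chain and one ortho position the methoxy group, so bromine should enter the remaining ortho carbon, as in the bromination of vanillin.

Step 2
Reactants: 2 2-(3-bromo-4-hydroxy-5-methoxyphenyl)acetic acid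
Product: 3 2-(3,4-dihydroxy-5-methoxyphenyl)acetic acid
Conditions: NaOH (aq., 8 equiv), Cu powder (10 mol%), reflux, N2; then HCl to pH 2
Reagents that add atoms: sodium hydroxide, [Na+].[OH-]
Why: Ullmann-type copper-mediated hydroxylation of an ortho-bromophenoxide, the transformation that turns 5-bromovanillin into 5-hydroxyvanillin, should replace bromide by hydroxide while the carboxylate and the aryl methyl ether are inert to aqueous base.

Step 3
Reactants: 3 2-(3,4-dihydroxy-5-methoxyphenyl)acetic acid
Product: 4 methyl 2-(3,4-dihydroxy-5-methoxyphenyl)acetate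
Conditions: MeOH, H2SO4 (cat.), reflux
Reagents that add atoms: methanol, CO
Why: Fischer esterification should cleanly mask the acid, which would otherwise consume MOMCl and quench the organozinc reagent later.

Step 4
Reactants: 4 methyl 2-(3,4-dihydroxy-5-methoxyphenyl)acetate
Product: 5 methyl 2-[3,4-bis(methoxymethoxy)-5-methoxyphenyl]acetate
Conditions: MOMCl (3 equiv), iPr2NEt (4 equiv), CH2Cl2, 0 °C → rt
Reagents that add atoms: chloromethyl methyl ether, COCCl
Why: O-alkylation of both catechol hydroxyls with the α-chloro ether under amine base (MOM ether formation) should leave the ester α-protons alone and gives acetals that survive every basic and organometallic step ahead.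

Step 5
Reactants: 5 methyl 2-[3,4-bis(methoxymethoxy)-5-methoxyphenyl]acetate
Product: 6 methyl 2-[2,6-dibromo-3,4-bis(methoxymethoxy)-5-methoxyphenyl]acetate
Conditions: NBS (2.2 equiv), MeCN, 0 °C → rt, dark
Reagents that add atoms: N-bromosuccinimide, O=C1CCC(=O)N1Br
Why: Electrophilic aromatic bromination with NBS in a polar solvent: the only two ring hydrogens (C2 and C6) are each ortho to one alkoxy group and para to another, so both should be replaced with no regiochemical choice, and the neutral medium spares the MOM acetals.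

Step 6
Reactants: 6 methyl 2-[2,6-dibromo-3,4-bis(methoxymethoxy)-5-methoxyphenyl]acetate
Product: 7 methyl 2-[3,4-bis(methoxymethoxy)-5-methoxy-2,6-bis(3-methylbut-2-en-1-yl)phenyl]acetate
Conditions: prenylZnBr (3 equiv, THF), Pd(OAc)2 (5 mol%), CPhos (10 mol%), THF, rt → 45 °C
Reagents that add atoms: prenylzinc bromide, CC(C)=CC[Zn]Br
Why: Linear-selective Negishi cross-coupling of an allylzinc halide: with the bulky biarylphosphine CPhos on palladium, reductive elimination should occur at the primary allyl terminus to give unbranched 3-methylbut-2-enyl groups, and allylzinc halides leave the ester alone at this temperature.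

Step 7
Reactants: 7 methyl 2-[3,4-bis(methoxymethoxy)-5-methoxy-2,6-bis(3-methylbut-2-en-1-yl)phenyl]acetate
Product: 8 N-methoxy-N-methyl-2-[3,4-bis(methoxymethoxy)-5-methoxy-2,6-bis(3-methylbut-2-en-1-yl)phenyl]acetamide
Conditions: MeNH(OMe)·HCl (3 equiv), iPrMgCl (6 equiv), THF, −20 → 0 °C
Reagents that add atoms: N,O-dimethylhydroxylamine hydrochloride, CNOC.Cl
Why: Ester aminolysis with the chloromagnesium amide of N,O-dimethylhydroxylamine (Weinreb amide synthesis) should work on this acetate carbonyl, which sits one carbon away from the crowded ring, and gives an acyl donor that is less C–H acidic than the ester and cannot over-add.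

Step 8
Reactants: 9 dehydroacetic acid (3-acetyl-4-hydroxy-6-methyl-2H-pyran-2-one)
Product: 11 methyl 3,5-dioxohexanoate, via methyl 2-acetyl-3,5-dioxohexanoate 10 (not isolated)
Conditions: Mg(OMe)2 (2 equiv), MeOH, reflux; then cold 1 M HCl
Reagents that add atoms: methanol, CO (delivered as magnesium methoxide, C[O-].C[O-].[Mg+2])
Why: Methoxide opens the pyranone lactone to the acetyl tricarbonyl ester 10, and a retro-Claisen deacetylation steered by magnesium chelation then removes the acetyl group as methyl acetate, the standard preparation of this diketo ester.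

Step 9
Reactants: 11 methyl 3,5-dioxohexanoate; 8 N-methoxy-N-methyl-2-[3,4-bis(methoxymethoxy)-5-methoxy-2,6-bis(3-methylbut-2-en-1-yl)phenyl]acetamide
Product: 13 methyl 8-[3,4-bis(methoxymethoxy)-5-methoxy-2,6-bis(3-methylbut-2-en-1-yl)phenyl]-3,5,7-trioxooctanoate, via trilithium trianion 12 (not isolated)
Conditions: 11 (2.5 equiv), LiN(iPr)2 (7.5 equiv), THF, −78 → 0 °C; then 8, −78 → −30 °C; aq. NH4Cl, 0 °C; used at once
Reagents that add atoms: none
Why: Acylation of a polyketide polyanion at its terminal, most basic carbanion (Harris-type trianion acylation, here with a Weinreb amide): the chelated tetrahedral adduct should hold until the quench, so no acidic triketone is released to consume trianion, and the lower C–H acidity of the amide, with the benzylic methylene twisted by two ortho prenyl groups, should let C-acylation outrun proton transfer.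

Step 10
Reactants: 13 methyl 8-[3,4-bis(methoxymethoxy)-5-methoxy-2,6-bis(3-methylbut-2-en-1-yl)phenyl]-3,5,7-trioxooctanoate
Product: 14 2-[3,4-bis(methoxymethoxy)-5-methoxy-2,6-bis(3-methylbut-2-en-1-yl)phenyl]-1-(2,4,6-trihydroxyphenyl)ethan-1-one
Conditions: Mg(OMe)2 (8 equiv), MeOH, rt → reflux; then aq. NH4Cl, 0 °C
Reagents that add atoms: none
Why: Excess Mg(OMe)2 should turn 13 into a magnesium-chelated polyenolate in which the C3, C5 and C7 ketones are all enolised and so switched off as electrophiles, leaving ester carbon C1 as the only acceptor; C6 of the C5/C7 chelate adds to it, the tetrahedral intermediate expels methoxide (intramolecular Claisen, Dieckmann-type condensation), and the cyclohexane-1,3,5-trione enolises irreversibly to the phloroglucinol. The closest known reaction type is the base-mediated Claisen cyclisation of 3,5,7-triketo esters to acylphloroglucinols of biomimetic polyketide chemistry. Ring A closes in a 6-exo-trig mode (enolate carbon C6 onto C1, carbonyl oxygen outside the ring), forming the bond that becomes C4a–C5 and leaving C7 as the exocyclic deoxybenzoin carbonyl (future C4) with C8 and ring B attached. No stereocentre is formed. The step needs Claisen closure (C6 onto C1) to beat aldol closure (C2 onto the C7 ketone, which would give a resorcylate) and O-acylation to a 4-hydroxy-2-pyrone: full enolisation under strongly basic, chelating conditions and shielding of C7 by the 2,6-diprenylbenzyl group disfavour the aldol, and any pyrone is reopened by methoxide and funnelled to the aromatic sink. MOM ethers, the aryl methyl ether and the prenyl groups are inert to methoxide, and ring A needs no protection.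

Step 11
Reactants: 14 2-[3,4-bis(methoxymethoxy)-5-methoxy-2,6-bis(3-methylbut-2-en-1-yl)phenyl]-1-(2,4,6-trihydroxyphenyl)ethan-1-one
Product: 16 3-[3,4-bis(methoxymethoxy)-5-methoxy-2,6-bis(3-methylbut-2-en-1-yl)phenyl]-5,7-dihydroxy-4H-chromen-4-one, via enaminone 15 (not isolated)
Conditions: DMF-DMA (3 equiv), THF, 65 °C
Reagents that add atoms: N,N-dimethylformamide dimethyl acetal, COC(OC)N(C)C
Why: Aminomethylenation of the activated benzylic methylene by the amide acetal, then intramolecular oxa-Michael addition–elimination of an ortho hydroxyl with loss of dimethylamine (the DMF-DMA deoxybenzoin-to-isoflavone synthesis), should close ring C; the two ortho hydroxyls are equivalent, so only one isoflavone can form, and the neutral conditions keep MOM and prenyl groups intact.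

Step 12
Reactants: 16 3-[3,4-bis(methoxymethoxy)-5-methoxy-2,6-bis(3-methylbut-2-en-1-yl)phenyl]-5,7-dihydroxy-4H-chromen-4-one
Product: 17 erythbigenin (3-[3,4-dihydroxy-5-methoxy-2,6-bis(3-methylbut-2-en-1-yl)phenyl]-5,7-dihydroxy-4H-chromen-4-one)
Conditions: 3 M aq. HCl, MeOH, 45 °C
Reagents that add atoms: none
Why: Acid-catalysed acetal exchange with methanol (MOM ether cleavage) should free both catechol hydroxyls, and dilute acid at moderate temperature should avoid acid-catalysed addition of the new 3'-hydroxyl to the neighbouring prenyl double bond (chroman formation).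

**Compound list**

1 | homovanillic acid (2-(4-hydroxy-3-methoxyphenyl)acetic acid) | COc1cc(CC(=O)O)ccc1O | starting material
2 | 2-(3-bromo-4-hydroxy-5-methoxyphenyl)acetic acid | COc1cc(CC(=O)O)cc(Br)c1O | intermediate
3 | 2-(3,4-dihydroxy-5-methoxyphenyl)acetic acid | COc1cc(CC(=O)O)cc(O)c1O | intermediate
4 | methyl 2-(3,4-dihydroxy-5-methoxyphenyl)acetate | COC(=O)Cc1cc(O)c(O)c(OC)c1 | intermediate
5 | methyl 2-[3,4-bis(methoxymethoxy)-5-methoxyphenyl]acetate | COC(=O)Cc1cc(OCOC)c(OCOC)c(OC)c1 | intermediate
6 | methyl 2-[2,6-dibromo-3,4-bis(methoxymethoxy)-5-methoxyphenyl]acetate | COC(=O)Cc1c(Br)c(OCOC)c(OCOC)c(OC)c1Br | intermediate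
7 | methyl 2-[3,4-bis(methoxymethoxy)-5-methoxy-2,6-bis(3-methylbut-2-en-1-yl)phenyl]acetate | COC(=O)Cc1c(CC=C(C)C)c(OCOC)c(OCOC)c(OC)c1CC=C(C)C | intermediate
8 | N-methoxy-N-methyl-2-[3,4-bis(methoxymethoxy)-5-methoxy-2,6-bis(3-methylbut-2-en-1-yl)phenyl]acetamide | CON(C)C(=O)Cc1c(CC=C(C)C)c(OCOC)c(OCOC)c(OC)c1CC=C(C)C | intermediate
9 | dehydroacetic acid (3-acetyl-4-hydroxy-6-methyl-2H-pyran-2-one) | CC(=O)C1=C(O)C=C(C)OC1=O | starting material
10 | methyl 2-acetyl-3,5-dioxohexanoate (not isolated) | COC(=O)C(C(C)=O)C(=O)CC(C)=O | intermediate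
11 | methyl 3,5-dioxohexanoate | COC(=O)CC(=O)CC(C)=O | intermediate
12 | trilithium trianion of methyl 3,5-dioxohexanoate (not isolated) | [Li+].[Li+].[Li+].C=C([O-])C=C([O-])C=C([O-])OC | intermediate
13 | methyl 8-[3,4-bis(methoxymethoxy)-5-methoxy-2,6-bis(3-methylbut-2-en-1-yl)phenyl]-3,5,7-trioxooctanoate | COC(=O)CC(=O)CC(=O)CC(=O)Cc1c(CC=C(C)C)c(OCOC)c(OCOC)c(OC)c1CC=C(C)C | intermediate
14 | 2-[3,4-bis(methoxymethoxy)-5-methoxy-2,6-bis(3-methylbut-2-en-1-yl)phenyl]-1-(2,4,6-trihydroxyphenyl)ethan-1-one | O=C(Cc1c(CC=C(C)C)c(OCOC)c(OCOC)c(OC)c1CC=C(C)C)c1c(O)cc(O)cc1O | intermediate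
15 | (E)-3-(dimethylamino)-2-[3,4-bis(methoxymethoxy)-5-methoxy-2,6-bis(3-methylbut-2-en-1-yl)phenyl]-1-(2,4,6-trihydroxyphenyl)prop-2-en-1-one (not isolated; either alkene isomer would cyclise) | CN(C)/C=C(/C(=O)c1c(O)cc(O)cc1O)c1c(CC=C(C)C)c(OCOC)c(OCOC)c(OC)c1CC=C(C)C | intermediate
16 | 3-[3,4-bis(methoxymethoxy)-5-methoxy-2,6-bis(3-methylbut-2-en-1-yl)phenyl]-5,7-dihydroxy-4H-chromen-4-one | COc1c(OCOC)c(OCOC)c(CC=C(C)C)c(-c2coc3cc(O)cc(O)c3c2=O)c1CC=C(C)C | intermediate
17 | erythbigenin (3-[3,4-dihydroxy-5-methoxy-2,6-bis(3-methylbut-2-en-1-yl)phenyl]-5,7-dihydroxy-4H-chromen-4-one) | COc1c(O)c(O)c(CC=C(C)C)c(-c2coc3cc(O)cc(O)c3c2=O)c1CC=C(C)C | target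

**Step count**

Total steps: 12. Longest linear sequence: 11 steps (steps 1–7 and 9–12); step 8 is a one-step side branch.

**Steps most likely to fail**

Step 10 (key step). What may go wrong: aldol closure of C2 onto the C7 ketone, or O-cyclisation to a 4-hydroxy-2-pyrone, outruns the Claisen closure, so that ring A forms with the wrong substitution or not at all. Fallback, setting out from 8 and returning at 17: ring A is brought in ready-made. Phloroglucinol with MOMCl and iPr2NEt should give 1,3,5-tris(methoxymethoxy)benzene F1. Ortho-lithiation with n-BuLi (THF, 0 °C) should give 2,4,6-tris(methoxymethoxy)phenyllithium F2. F2 should add to Weinreb amide 8 to give 2-[3,4-bis(methoxymethoxy)-5-methoxy-2,6-bis(3-methylbut-2-en-1-yl)phenyl]-1-[2,4,6-tris(methoxymethoxy)phenyl]ethan-1-one F3. Heating F3 in neat DMF-DMA should give the enaminone (E)-3-(dimethylamino)-2-[3,4-bis(methoxymethoxy)-5-methoxy-2,6-bis(3-methylbut-2-en-1-yl)phenyl]-1-[2,4,6-tris(methoxymethoxy)phenyl]prop-2-en-1-one F4. HCl in MeOH should then remove all five MOM groups, and the freed ortho hydroxyl should close ring C with loss of dimethylamine, arriving directly at 17.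

Step 9. What may go wrong: proton transfer from the benzylic methylene of 8 to the strongly basic trianion instead of C-acylation, or base-induced breakdown of the N-methoxy amide, returning starting materials. Fallback, setting out from 8 and returning at 13: the electrophile is lowered to the aldehyde oxidation level. LiAlH4 (THF, −78 °C) should reduce 8 to 2-[3,4-bis(methoxymethoxy)-5-methoxy-2,6-bis(3-methylbut-2-en-1-yl)phenyl]acetaldehyde F5. Trianion 12 should add to F5 at −78 °C (aldol addition, faster than enolisation) to give racemic methyl 8-[3,4-bis(methoxymethoxy)-5-methoxy-2,6-bis(3-methylbut-2-en-1-yl)phenyl]-7-hydroxy-3,5-dioxooctanoate F6. Dess–Martin periodinane (NaHCO3, CH2Cl2, 0 °C) should oxidise the C7 carbinol to the ketone, giving 13 and erasing the transient stereocentre.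

Step 6. What may go wrong: coupling through the tertiary end of the allyl unit (branched 1,1-dimethylallyl groups), slow oxidative addition at the doubly flanked C–Br bonds with protodebromination, or addition of the allylzinc to the ester. Fallback, setting out from 6 and returning at 7: a double Stille coupling with allyltributylstannane (Pd(PPh3)4, DMF, 100 °C), which has no regiochemical ambiguity, should give methyl 2-[2,6-diallyl-3,4-bis(methoxymethoxy)-5-methoxyphenyl]acetate F7. Olefin cross-metathesis of F7 with excess 2-methylbut-2-ene (second-generation Grubbs catalyst, CH2Cl2, 40 °C) should convert both allyl groups into prenyl groups, giving 7.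

Further compounds
F1 | step 10 | 1,3,5-tris(methoxymethoxy)benzene | COCOc1cc(OCOC)cc(OCOC)c1
F2 | step 10 | 2,4,6-tris(methoxymethoxy)phenyllithium | [Li]c1c(OCOC)cc(OCOC)cc1OCOC
F3 | step 10 | 2-[3,4-bis(methoxymethoxy)-5-methoxy-2,6-bis(3-methylbut-2-en-1-yl)phenyl]-1-[2,4,6-tris(methoxymethoxy)phenyl]ethan-1-one | COCOc1cc(OCOC)c(C(=O)Cc2c(CC=C(C)C)c(OCOC)c(OCOC)c(OC)c2CC=C(C)C)c(OCOC)c1
F4 | step 10 | (E)-3-(dimethylamino)-2-[3,4-bis(methoxymethoxy)-5-methoxy-2,6-bis(3-methylbut-2-en-1-yl)phenyl]-1-[2,4,6-tris(methoxymethoxy)phenyl]prop-2-en-1-one | CN(C)/C=C(/C(=O)c1c(OCOC)cc(OCOC)cc1OCOC)c1c(CC=C(C)C)c(OCOC)c(OCOC)c(OC)c1CC=C(C)C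
F5 | step 9 | 2-[3,4-bis(methoxymethoxy)-5-methoxy-2,6-bis(3-methylbut-2-en-1-yl)phenyl]acetaldehyde | O=CCc1c(CC=C(C)C)c(OCOC)c(OCOC)c(OC)c1CC=C(C)C
F6 | step 9 | methyl 8-[3,4-bis(methoxymethoxy)-5-methoxy-2,6-bis(3-methylbut-2-en-1-yl)phenyl]-7-hydroxy-3,5-dioxooctanoate (racemic) | COC(=O)CC(=O)CC(=O)CC(O)Cc1c(CC=C(C)C)c(OCOC)c(OCOC)c(OC)c1CC=C(C)C
F7 | step 6 | methyl 2-[2,6-diallyl-3,4-bis(methoxymethoxy)-5-methoxyphenyl]acetate | COC(=O)Cc1c(CC=C)c(OCOC)c(OCOC)c(OC)c1CC=C
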